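**Retrosynthetic overview**

1. Feature: in the 2H-chromene the quaternary carbon C2 lies between ring oxygen O1 and side-chain methylene C1'. C2'–C5', the C4' methyl and the C5' hydroxyl are exactly the atoms of 2-methyl-2-vinyloxirane, so O1–C2 and C1'–C2' can be made in one divalent-palladium cycle.
2. Target 19 ⇒ bis-silyl ether 18 ⇒ B-alkyl Suzuki–Miyaura disconnection of the C6–CH2 bond: bromochromene 13 plus the borane from styrene 16 (from 2,3-dihydroxybenzaldehyde).
3. 13 ⇒ chroman 10: the C3=C4 bond is introduced by DDQ dehydrogenation of the acetate of 10.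
4. 10 ⇒ phenol 6 + oxirane 7 (key step; the pyran ring is the only ring formed, both benzene rings are bought). 6 ⇒ 5-bromosalicylaldehyde + 2-methylallylmagnesium chloride through an ortho-quinone methide.

Key step: step 4

Remark: side-chain carbons are called C1' (on C2) to C5' (CH2OH). The ligand antipode is assigned by analogy with Wacker–Heck chroman closures; if the sense of induction proves opposite, the (S,S) ligand is used instead.

**Route**

Step 1
Reactants: 1 5-bromosalicylaldehyde
Product: 2 tert-butyl (4-bromo-2-formylphenyl) carbonate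
Conditions: Boc2O, iPr2NEt, DMAP (cat.), THF, rt
Reagents that add atoms: di-tert-butyl dicarbonate, CC(C)(C)OC(=O)OC(=O)OC(C)(C)C
Why: DMAP-catalysed O-acylation of the phenol installs the carbonate that later triggers ortho-quinone methide formation.

Step 2
Reactants: 2 tert-butyl (4-bromo-2-formylphenyl) carbonate
Product: 3 tert-butyl [4-bromo-2-(hydroxymethyl)phenyl] carbonate
Conditions: BH3·THF, THF, 0 °C; aq. NH4Cl
Reagents that add atoms: none
Why: Borane reduction of the aldehyde runs without a free alkoxide, so the carbonate does not migrate prematurely, and the aryl carbonate and the C–Br bond are inert to it.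

Step 3
Reactants: 3 tert-butyl [4-bromo-2-(hydroxymethyl)phenyl] carbonate; 4 2-methylallylmagnesium chloride
Product: 6 4-bromo-2-(3-methylbut-3-en-1-yl)phenol, via ortho-quinone methide 5 (not isolated)
Conditions: 4 (2.5 equiv), THF, −78 °C → rt; sat. aq. NH4Cl
Reagents that add atoms: none
Why: The first equivalent of Grignard reagent deprotonates the alcohol, the carbonate migrates to the benzylic oxygen and is expelled from the phenoxide, and the second equivalent adds to the exocyclic methylene of ortho-quinone methide 5 (1,4-addition with rearomatisation), while the neutral work-up avoids acid closure to 2,2-dimethylchroman.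

Step 4
Reactants: 6 4-bromo-2-(3-methylbut-3-en-1-yl)phenol; 7 2-methyl-2-vinyloxirane (racemic, 4 equiv)
Product: 10 (2E)-5-[(2S)-6-bromo-2-methylchroman-2-yl]-2-methylpent-2-en-1-ol, via primary alkylpalladium 8 (not isolated), via secondary alkylpalladium 9 (not isolated)
Conditions: Pd(OCOCF3)2 (10 mol%), (R,R)-Bn-BOXAX [(R)-2,2'-bis((R)-4-benzyl-4,5-dihydrooxazol-2-yl)-1,1'-binaphthyl] (20 mol%), p-benzoquinone (20 mol%), 4 Å molecular sieves, CH2Cl2, rt, dark
Reagents that add atoms: none
Why: Proposed new method: the divalent palladium–bisoxazoline complex activates the 1,1-disubstituted alkene of 6 and the phenol oxygen adds to its substituted carbon (oxypalladation, O1–C2, with release of CF3CO2H), giving primary alkylpalladium 8, which cannot undergo β-hydride elimination because C2 is quaternary and therefore inserts the vinyl group of 7 with carbon bonding to the terminal CH2 (C1'–C2') and palladium moving to the carbon next to the oxirane (9); strain-assisted β-oxygen elimination then opens the oxirane to the C3'=C4' alkene and the CF3CO2H set free earlier protonates the Pd–O bond and returns Pd(OCOCF3)2, so palladium stays divalent throughout and the five carbons of 7 become C2'–C5' and the C4' methyl with the hydroxyl already in place. The closest known reaction types are the enantioselective domino Wacker–Heck cyclisation of 2-(3-methylbut-3-enyl)phenols with acrylates under this catalyst system, the oxyallylation of alkenyl phenols in which a divalent alkylpalladium inserts an allyl halide and turns over by β-halide elimination, and Heck-type additions of organopalladium species to vinyl oxiranes that end in ring opening to allylic alcohols; what is new is their combination in one enantioselective cycle. The pyran ring closes in 6-exo-trig mode. The C2 stereocenter is set by the ligand, which must direct the oxygen to the Si face of the alkene carbon (priorities CH2CH2Ar > =CH2 > CH3) to give S. The step needs chemoselectivity for insertion over ionisation of 7 and over reaction at C–Br, which the absence of zerovalent palladium secures (p-benzoquinone returns any stray zerovalent palladium to the divalent state), and regioselectivity of O-attack, which the 1,1-disubstitution secures. It also needs E geometry, which is decided by the diastereotopic face of the vinyl group that inserts and by a uniform syn course of the β-oxygen elimination, with the chain expected to avoid the CH2O arm; this is the least secure element.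

Step 5
Reactants: 10 (2E)-5-[(2S)-6-bromo-2-methylchroman-2-yl]-2-methylpent-2-en-1-ol
Product: 11 (2E)-5-[(2S)-6-bromo-2-methylchroman-2-yl]-2-methylpent-2-en-1-yl acetate
Conditions: Ac2O, pyridine, DMAP (cat.), CH2Cl2, 0 °C → rt
Reagents that add atoms: acetic anhydride, CC(=O)OC(C)=O
Why: Acylation of the primary allylic alcohol gives an ester that cannot be oxidised to the enal and that deactivates the side-chain alkene toward DDQ in the next step.

Step 6
Reactants: 11 (2E)-5-[(2S)-6-bromo-2-methylchroman-2-yl]-2-methylpent-2-en-1-yl acetate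
Product: 12 (2E)-5-[(2S)-6-bromo-2-methyl-2H-chromen-2-yl]-2-methylpent-2-en-1-yl acetate
Conditions: DDQ (1.5 equiv), benzene, 80 °C, dark
Reagents that add atoms: none
Why: DDQ abstracts hydride from benzylic C4, whose cation is stabilised by O1 through the arene, and loss of a C3 proton gives the C3=C4 bond (quinone dehydrogenation of a chroman to a 2H-chromene), while quaternary C2 is not involved.

Step 7
Reactants: 12 (2E)-5-[(2S)-6-bromo-2-methyl-2H-chromen-2-yl]-2-methylpent-2-en-1-yl acetate
Product: 13 (2E)-5-[(2S)-6-bromo-2-methyl-2H-chromen-2-yl]-2-methylpent-2-en-1-ol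
Conditions: K2CO3 (cat.), MeOH, 0 °C → rt
Reagents that add atoms: none
Why: Base-catalysed transesterification frees the allylic alcohol before the cross-coupling, so that no allylic ester is exposed to zerovalent palladium, which could ionise it in Tsuji–Trost fashion.

Step 8
Reactants: 14 2,3-dihydroxybenzaldehyde
Product: 15 2,3-bis(tert-butyldimethylsilyloxy)benzaldehyde
Conditions: TBSCl, imidazole, DMF, rt
Reagents that add atoms: tert-butyldimethylsilyl chloride, CC(C)(C)[Si](C)(C)Cl
Why: Silylation of both phenols masks the oxidation-prone catechol with groups that buffered fluoride removes at the end without acid or strong base.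

Step 9
Reactants: 15 2,3-bis(tert-butyldimethylsilyloxy)benzaldehyde
Product: 16 1,2-bis(tert-butyldimethylsilyloxy)-3-vinylbenzene
Conditions: Ph3PCH3Br, NaN(SiMe3)2, THF, 0 °C; then 15, 0 °C → rt
Reagents that add atoms: methyltriphenylphosphonium bromide, C[P+](c1ccccc1)(c1ccccc1)c1ccccc1.[Br-]
Why: Wittig methylenation with the preformed, alkoxide-free ylide converts the aldehyde into the styrene without touching the aryl silyl ethers.

Step 10
Reactants: 13 (2E)-5-[(2S)-6-bromo-2-methyl-2H-chromen-2-yl]-2-methylpent-2-en-1-ol; 16 1,2-bis(tert-butyldimethylsilyloxy)-3-vinylbenzene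
Product: 18 (2E)-5-[(2S)-6-{2-[2,3-bis(tert-butyldimethylsilyloxy)phenyl]ethyl}-2-methyl-2H-chromen-2-yl]-2-methylpent-2-en-1-ol, via alkylborane 17 (not isolated)
Conditions: 16 (1.6 equiv), 9-BBN (1.5 equiv), THF, 0 °C → rt; then 13 (1.0 equiv), PdCl2(dppf) (5 mol%), aq. K3PO4 (3 equiv), DMF, 50 °C, dark
Reagents that add atoms: none
Why: 9-BBN adds to the styrene with boron on the terminal carbon, and the primary alkylborane 17 transfers its alkyl group to the arylpalladium bromide formed at C6 (B-alkyl Suzuki–Miyaura coupling), with the chromene alkene, the trisubstituted alkene and the free alcohol as spectators since no B–H remains.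

Step 11
Reactants: 18 (2E)-5-[(2S)-6-{2-[2,3-bis(tert-butyldimethylsilyloxy)phenyl]ethyl}-2-methyl-2H-chromen-2-yl]-2-methylpent-2-en-1-ol
Product: 19 3-{2-[(2S)-2-[(3E)-5-hydroxy-4-methylpent-3-en-1-yl]-2-methyl-2H-chromen-6-yl]ethyl}benzene-1,2-diol
Conditions: Bu4NF (2.5 equiv), AcOH (2.5 equiv), THF, 0 °C, argon, dark
Reagents that add atoms: none
Why: Fluoride desilylation cleaves both aryl Si–O bonds, and the acetic acid buffer keeps the liberated catechol protonated and so protects it from air oxidation while leaving the chromene and the allylic alcohol untouched.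

**Compound list**

1 | 5-bromosalicylaldehyde | O=Cc1cc(Br)ccc1O | starting material
2 | tert-butyl (4-bromo-2-formylphenyl) carbonate | CC(C)(C)OC(=O)Oc1ccc(Br)cc1C=O | intermediate
3 | tert-butyl [4-bromo-2-(hydroxymethyl)phenyl] carbonate | CC(C)(C)OC(=O)Oc1ccc(Br)cc1CO | intermediate
4 | 2-methylallylmagnesium chloride | C=C(C)C[Mg]Cl | starting material
5 | 4-bromo-6-methylidenecyclohexa-2,4-dien-1-one (ortho-quinone methide) | C=C1C=C(Br)C=CC1=O | intermediate (not isolated)
6 | 4-bromo-2-(3-methylbut-3-en-1-yl)phenol | C=C(C)CCc1cc(Br)ccc1O | intermediate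
7 | 2-methyl-2-vinyloxirane (racemic) | C=CC1(C)CO1 | starting material
8 | {[6-bromo-2-methylchroman-2-yl]methyl}palladium trifluoroacetate, C2 arranged as in 10 (bisoxazoline ligand on palladium not drawn) | O=C(O[Pd]C[C@@]1(C)CCc2cc(Br)ccc2O1)C(F)(F)F | intermediate (not isolated)
9 | {3-[6-bromo-2-methylchroman-2-yl]-1-(2-methyloxiran-2-yl)propyl}palladium trifluoroacetate, C2 arranged as in 10, mixture at the two new centers (bisoxazoline ligand not drawn) | O=C(O[Pd]C(CC[C@@]1(C)CCc2cc(Br)ccc2O1)C3(C)CO3)C(F)(F)F | intermediate (not isolated)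
10 | (2E)-5-[(2S)-6-bromo-2-methylchroman-2-yl]-2-methylpent-2-en-1-ol | C/C(=C\CC[C@@]1(C)CCc2cc(Br)ccc2O1)CO | intermediate
11 | (2E)-5-[(2S)-6-bromo-2-methylchroman-2-yl]-2-methylpent-2-en-1-yl acetate | C/C(=C\CC[C@@]1(C)CCc2cc(Br)ccc2O1)COC(C)=O | intermediate
12 | (2E)-5-[(2S)-6-bromo-2-methyl-2H-chromen-2-yl]-2-methylpent-2-en-1-yl acetate | C/C(=C\CC[C@@]1(C)C=Cc2cc(Br)ccc2O1)COC(C)=O | intermediate
13 | (2E)-5-[(2S)-6-bromo-2-methyl-2H-chromen-2-yl]-2-methylpent-2-en-1-ol | C/C(=C\CC[C@@]1(C)C=Cc2cc(Br)ccc2O1)CO | intermediate
14 | 2,3-dihydroxybenzaldehyde | O=Cc1cccc(O)c1O | starting material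
15 | 2,3-bis(tert-butyldimethylsilyloxy)benzaldehyde | O=Cc1cccc(O[Si](C)(C)C(C)(C)C)c1O[Si](C)(C)C(C)(C)C | intermediate
16 | 1,2-bis(tert-butyldimethylsilyloxy)-3-vinylbenzene | C=Cc1cccc(O[Si](C)(C)C(C)(C)C)c1O[Si](C)(C)C(C)(C)C | intermediate
17 | 9-{2-[2,3-bis(tert-butyldimethylsilyloxy)phenyl]ethyl}-9-borabicyclo[3.3.1]nonane | CC(C)(C)[Si](C)(C)Oc1cccc(CCB2C3CCCC2CCC3)c1O[Si](C)(C)C(C)(C)C | intermediate (not isolated)
18 | (2E)-5-[(2S)-6-{2-[2,3-bis(tert-butyldimethylsilyloxy)phenyl]ethyl}-2-methyl-2H-chromen-2-yl]-2-methylpent-2-en-1-ol | C/C(=C\CC[C@@]1(C)C=Cc2cc(CCc3cccc(O[Si](C)(C)C(C)(C)C)c3O[Si](C)(C)C(C)(C)C)ccc2O1)CO | intermediate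
19 | 3-{2-[(2S)-2-[(3E)-5-hydroxy-4-methylpent-3-en-1-yl]-2-methyl-2H-chromen-6-yl]ethyl}benzene-1,2-diol | C/C(=C\CC[C@@]1(C)C=Cc2cc(CCc3cccc(O)c3O)ccc2O1)CO | target

**Step count**

Total: 11 steps. Longest linear sequence: 9 steps (steps 1–7, 10, 11); the styrene branch (steps 8, 9) joins at step 10.

**Steps most likely to fail**

1. Step 4 (proposed new method). Three processes may defeat it.
   - Insertion of the weakly activated vinyl group into the primary alkylpalladium may be too slow, so that protodepalladation or decomposition of the oxirane takes over (acid-promoted opening by the phenol, ionisation by stray zerovalent palladium).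
   - β-Hydride elimination at C2' may compete with β-oxygen elimination.
   - The insertion may show poor face selectivity relative to the oxirane and so give an E/Z mixture.

   Fallback, known chemistry only, setting out from 6 and returning at 10:
   - Enantioselective domino Wacker/carbonylation/methoxylation of 6 (Pd(OCOCF3)2, the same ligand, CO at 1 atm, MeOH, p-benzoquinone as stoichiometric reoxidant, CH2Cl2, rt) should give methyl 2-[(2R)-6-bromo-2-methylchroman-2-yl]acetate F1.
   - iBu2AlH (CH2Cl2, −78 °C) should reduce it to 2-[(2R)-6-bromo-2-methylchroman-2-yl]acetaldehyde F2.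
   - Wittig reaction with MeOCH2PPh3Cl/NaN(SiMe3)2 (THF, 0 °C) should give the enol ether (2R)-6-bromo-2-(3-methoxyprop-2-en-1-yl)-2-methylchroman F3.
   - Aqueous HCl in THF should hydrolyse it to the homologous aldehyde 3-[(2R)-6-bromo-2-methylchroman-2-yl]propanal F4.
   - The stabilised ylide Ph3P=C(CH3)CO2Et (toluene, 80 °C) should give, E-selectively, ethyl (2E)-5-[(2S)-6-bromo-2-methylchroman-2-yl]-2-methylpent-2-enoate F5.
   - iBu2AlH (CH2Cl2, −78 °C) should reduce the ester to 10.

2. Step 6. Hydride abstraction at C4 may be slow on the bromine-deactivated ring, so that DDQ attacks allylic positions of the side chain instead. Prolonged heating may also erode the C2 configuration through reversible electrocyclic opening of the chromene.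

   Fallback, setting out from 1 and 4 and returning at 13, carries the C4 oxygen from the start:
   - 2-Methylallylmagnesium chloride (2.2 equiv, THF, −78 → 0 °C) adds to the aldehyde of 1 to give racemic 4-bromo-2-(1-hydroxy-3-methylbut-3-en-1-yl)phenol F6.
   - This diol is taken through the conditions of step 4 with 7, with NaHCO3 added as a buffer so that the ortho-hydroxybenzylic alcohol is not ionised. It should give (2E)-5-[(2S)-6-bromo-4-hydroxy-2-methylchroman-2-yl]-2-methylpent-2-en-1-ol F7 as a mixture of C4 epimers.
   - p-Toluenesulfonic acid (cat., benzene, 50 °C) then removes the C4 hydroxyl by E1 dehydration through the O1-stabilised benzylic cation, which ionises far more readily than the primary allylic alcohol. This gives 13 directly, so steps 5 to 7 fall away.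

3. Step 10. Transmetalation of the alkylborane may be slow, so that the arylpalladium bromide is reduced instead, and the aqueous base may strip the aryl silyl ethers during the coupling.

   Fallback, setting out from 16 and 13 and returning at 18, is a base-free reductive coupling:
   - Hydroboration–oxidation of 16 (9-BBN, THF; then NaBO3·4H2O) should give 2-[2,3-bis(tert-butyldimethylsilyloxy)phenyl]ethanol F8.
   - Appel reaction (CBr4, PPh3, CH2Cl2, 0 °C) should give 1-(2-bromoethyl)-2,3-bis(tert-butyldimethylsilyloxy)benzene F9.
   - Nickel-catalysed reductive cross-electrophile coupling of F9 with 13 (NiBr2 as its 1,2-dimethoxyethane adduct, 4,4'-di-tert-butyl-2,2'-bipyridine, Zn dust, NaI, N,N-dimethylacetamide, 60 °C) should join C6 to the primary alkyl carbon and give 18.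

**Further compounds**

F1 | step 4 | methyl 2-[(2R)-6-bromo-2-methylchroman-2-yl]acetate | COC(=O)C[C@@]1(C)CCc2cc(Br)ccc2O1
F2 | step 4 | 2-[(2R)-6-bromo-2-methylchroman-2-yl]acetaldehyde | O=CC[C@@]1(C)CCc2cc(Br)ccc2O1
F3 | step 4 | (2R)-6-bromo-2-(3-methoxyprop-2-en-1-yl)-2-methylchroman (E/Z mixture) | COC=CC[C@@]1(C)CCc2cc(Br)ccc2O1
F4 | step 4 | 3-[(2R)-6-bromo-2-methylchroman-2-yl]propanal | O=CCC[C@@]1(C)CCc2cc(Br)ccc2O1
F5 | step 4 | ethyl (2E)-5-[(2S)-6-bromo-2-methylchroman-2-yl]-2-methylpent-2-enoate | CCOC(=O)/C(C)=C/CC[C@@]1(C)CCc2cc(Br)ccc2O1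
F6 | step 6 | 4-bromo-2-(1-hydroxy-3-methylbut-3-en-1-yl)phenol (racemic) | C=C(C)CC(O)c1cc(Br)ccc1O
F7 | step 6 | (2E)-5-[(2S)-6-bromo-4-hydroxy-2-methylchroman-2-yl]-2-methylpent-2-en-1-ol (C4 epimers) | C/C(=C\CC[C@@]1(C)CC(O)c2cc(Br)ccc2O1)CO
F8 | step 10 | 2-[2,3-bis(tert-butyldimethylsilyloxy)phenyl]ethanol | OCCc1cccc(O[Si](C)(C)C(C)(C)C)c1O[Si](C)(C)C(C)(C)C
F9 | step 10 | 1-(2-bromoethyl)-2,3-bis(tert-butyldimethylsilyloxy)benzene | BrCCc1cccc(O[Si](C)(C)C(C)(C)C)c1O[Si](C)(C)C(C)(C)C
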